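The route rests on disconnecting the C2–C3 bond of the dihydrofuran ring (ring B; benzofuran numbering O1, C2, C3, C3a–C7a). C3 is traced back to a formyl carbon on the acylphloroglucinol ring (ring A) and C2 to the OCH2 carbon of a methallyl aryl ether. The key step exploits that C2–H is both allylic and alpha to O1 and lies 1,5 to C3: a cobalt-bound carbene radical at C3, released from a tosylhydrazone, abstracts this hydrogen and closes ring B, setting the 2R stereocentre under catalyst control in one operation. The precursor is a bis-pivalate-protected 2-(methallyloxy)benzaldehyde tosylhydrazone; the pyranone (ring C) is joined last through the C7 methylene bridge.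

Key step: step 5

Remark on the chemistry: trimethyl(pent-2-en-3-yloxy)silane 11 is taken as a commercial E/Z mixture (otherwise one step from pentan-3-one); its alkene geometry is lost in step 7.

Step 1
Reactants: 1 phlorisobutyrophenone (2-methyl-1-(2,4,6-trihydroxyphenyl)propan-1-one); 2 methallyl bromide (3-bromo-2-methylprop-1-ene)
Product: 3 1-[2,6-dihydroxy-4-(2-methylprop-2-en-1-yloxy)phenyl]-2-methylpropan-1-one
Conditions: 2 (1.05 equiv), K2CO3 (1.1 equiv), acetone, reflux
Reagents that add atoms: none
Why: Williamson etherification in which the 4-hydroxyl, the most acidic and the only one not hydrogen-bonded to the ketone, should be alkylated selectively, giving a product whose mirror plane makes the two free ring positions equivalent for step 2.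

Step 2
Reactants: 3 the 4-O-methallyl ether
Product: 5 2,4-dihydroxy-6-(2-methylprop-2-en-1-yloxy)-3-(2-methylpropanoyl)benzaldehyde, via iminium chloride 4 (not isolated)
Conditions: POCl3 (1.2 equiv), DMF (3 equiv), EtOAc, 0 °C to rt; then H2O, rt
Reagents that add atoms: N,N-dimethylformamide CN(C)C=O; water O
Why: Vilsmeier–Haack formylation of a ring carbon activated by three oxygen donors, where the two free positions are identical by symmetry, the first formyl group deactivates the ring against a second, and the isolated 1,1-disubstituted alkene and the hindered isobutyryl group should not react with the chloroiminium salt at this temperature.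

Step 3
Reactants: 5 the formylated diol
Product: 6 4-formyl-5-(2-methylprop-2-en-1-yloxy)-2-(2-methylpropanoyl)-1,3-phenylene bis(2,2-dimethylpropanoate)
Conditions: PivCl (3 equiv), Et3N (4 equiv), DMAP (0.2 equiv), CH2Cl2, 0 °C to reflux
Reagents that add atoms: pivaloyl chloride CC(C)(C)C(=O)Cl
Why: DMAP-catalysed O-acylation overcomes the hydrogen bonding of both phenols, and pivalates are chosen because they resist Cs2CO3 in an aprotic solvent, carry no C–H bond 1,5 to the future carbene carbon, and mask phenols that would otherwise turn an ortho- or para-hydroxyaryl carbene into a quinone methide.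

Step 4
Reactants: 6 the bis-pivalate aldehyde
Product: 7 (E)-N-tosylhydrazone of 6
Conditions: TsNHNH2 (1.05 equiv), MeOH, rt
Reagents that add atoms: p-toluenesulfonyl hydrazide Cc1ccc(cc1)S(=O)(=O)NN
Why: Hydrazone condensation, in which the aldehyde should react far faster than the di-ortho-substituted, branched aryl ketone, so that only the formyl group is converted.

Step 5
Reactants: 7 the tosylhydrazone
Product: 9 (2R)-5-(2-methylpropanoyl)-2-(prop-1-en-2-yl)-2,3-dihydro-1-benzofuran-4,6-diyl bis(2,2-dimethylpropanoate), via aryldiazomethane 8 (not isolated)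
Conditions: Co(3,5-DitBu-QingPhyrin) (5 mol%, the D2-symmetric chiral amidoporphyrin complex of divalent cobalt, ligand antipode that gives 2R), Cs2CO3 (2 equiv), 1,4-dioxane, 40 °C
Reagents that add atoms: none
Why: Cs2CO3 converts 7 by Bamford–Stevens loss of p-toluenesulfinate into aryldiazomethane 8, which the divalent cobalt metalloradical activates with loss of N2 to a cobalt-bound benzylic radical at C3 (a trivalent cobalt carbene radical); this radical abstracts a hydrogen from the OCH2 carbon through a six-membered 1,5-hydrogen atom transfer, and the resulting aryloxy-substituted allyl radical bonds to C3 with release of divalent cobalt. The closest known reaction types are the cobalt-porphyrin-catalysed enantioselective radical 1,5-C–H alkylation of aryldiazomethanes generated from aldehyde tosylhydrazones, which gives 2-substituted benzo-fused five-membered heterocycles, and the metalloporphyrin-catalysed carbene C–H insertion of 2-alkoxyaryl tosylhydrazone salts to 2,3-dihydrobenzofurans. Ring B closes in a 5-exo-tet radical substitution at the Co–C3 bond, which forms the C3–C2 bond. The C2 stereocentre is set by the chiral cavity of the amidoporphyrin, which selects the enantiotopic hydrogen that is abstracted and the face of the planar allyl radical that bonds to C3. The step needs chemoselectivity for C–H abstraction over capture of the diazo group or the carbene radical by the methallyl C=C, and regioselectivity for the oxygen-bearing allyl terminus: the first should be secured by the weak, doubly activated (allylic and alpha-oxy) C–H bond held 1,5 to C3, whereas alkene capture needs a seven-membered approach to a 1,1-disubstituted alkene, the second by five- over seven-membered ring closure, and the pivalates offer no competing 1,5-hydrogen.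

Step 6
Reactants: 9 the (2R)-bis-pivalate
Product: 10 1-[(2R)-4,6-dihydroxy-2-(prop-1-en-2-yl)-2,3-dihydro-1-benzofuran-5-yl]-2-methylpropan-1-one
Conditions: NaOMe (2.5 equiv), MeOH, 0 °C to rt; then 1 M HCl to pH 5
Reagents that add atoms: none
Why: Methanolysis (transesterification) of aryl pivalates, which are activated as esters of acidic, carbonyl-flanked phenols, should free both hydroxyls while the ketone, the isopropenyl group and the C2 stereocentre, which has no acidic hydrogen, stay untouched.

Step 7
Reactants: 11 trimethyl(pent-2-en-3-yloxy)silane; 12 malonyl dichloride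
Product: 14 6-ethyl-4-hydroxy-5-methyl-2H-pyran-2-one, via 4-methyl-3,5-dioxoheptanoyl chloride 13 (not isolated)
Conditions: Et2O, −78 °C to rt; then aqueous work-up
Reagents that add atoms: none
Why: C-acylation of the silyl enol ether by malonyl dichloride gives diketo acid chloride 13, whose enol oxygen closes onto the second acid chloride to give the 4-hydroxy-2-pyranone (acylation–lactonisation).

Step 8
Reactants: 10 the (2R)-dihydrobenzofuran diol; 14 the pyranone
Product: 17 target (CNP0206652.1), via pyranone Mannich base 15 (not isolated), via methylene-dione 16 (not isolated)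
Conditions: 14, Eschenmoser's salt (1.05 equiv), CH2Cl2, rt; then 10 (1.0 equiv), 40 °C
Reagents that add atoms: Eschenmoser's salt (N,N-dimethylmethyleneiminium iodide) C=[N+](C)C.[I-]
Why: Mannich reaction at C3 of the pyranone gives 15, which loses dimethylamine to the Michael acceptor 16, and this is trapped in a Friedel–Crafts-type conjugate addition by C7 of 10, the only unsubstituted ring carbon, flanked by O1 and the C6 hydroxyl, under conditions mild enough to leave the allylic aryl ether stereocentre intact.

Compound list
1 | phlorisobutyrophenone, 2-methyl-1-(2,4,6-trihydroxyphenyl)propan-1-one | CC(C)C(=O)c1c(O)cc(O)cc1O | starting material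
2 | methallyl bromide, 3-bromo-2-methylprop-1-ene | C=C(C)CBr | starting material
3 | 1-[2,6-dihydroxy-4-(2-methylprop-2-en-1-yloxy)phenyl]-2-methylpropan-1-one | CC(C)C(=O)c1c(O)cc(OCC(C)=C)cc1O | intermediate
4 | aryl N,N-dimethyliminium chloride of the Vilsmeier step (not isolated) | CC(C)C(=O)c1c(O)cc(OCC(C)=C)c(C=[N+](C)C)c1O.[Cl-] | intermediate
5 | 2,4-dihydroxy-6-(2-methylprop-2-en-1-yloxy)-3-(2-methylpropanoyl)benzaldehyde | CC(C)C(=O)c1c(O)cc(OCC(C)=C)c(C=O)c1O | intermediate
6 | 4-formyl-5-(2-methylprop-2-en-1-yloxy)-2-(2-methylpropanoyl)-1,3-phenylene bis(2,2-dimethylpropanoate) | CC(C)C(=O)c1c(OC(=O)C(C)(C)C)cc(OCC(C)=C)c(C=O)c1OC(=O)C(C)(C)C | intermediate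
7 | (E)-N-tosylhydrazone of 6 | CC(C)C(=O)c1c(OC(=O)C(C)(C)C)cc(OCC(C)=C)c(/C=N/NS(=O)(=O)c2ccc(C)cc2)c1OC(=O)C(C)(C)C | intermediate
8 | aryldiazomethane from 7 (not isolated) | CC(C)C(=O)c1c(OC(=O)C(C)(C)C)cc(OCC(C)=C)c(C=[N+]=[N-])c1OC(=O)C(C)(C)C | intermediate
9 | (2R)-5-(2-methylpropanoyl)-2-(prop-1-en-2-yl)-2,3-dihydro-1-benzofuran-4,6-diyl bis(2,2-dimethylpropanoate) | C=C(C)[C@H]1Cc2c(OC(=O)C(C)(C)C)c(C(=O)C(C)C)c(OC(=O)C(C)(C)C)cc2O1 | intermediate
10 | 1-[(2R)-4,6-dihydroxy-2-(prop-1-en-2-yl)-2,3-dihydro-1-benzofuran-5-yl]-2-methylpropan-1-one | C=C(C)[C@H]1Cc2c(O)c(C(=O)C(C)C)c(O)cc2O1 | intermediate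
11 | trimethyl(pent-2-en-3-yloxy)silane, E/Z mixture | CC=C(CC)O[Si](C)(C)C | starting material
12 | malonyl dichloride | O=C(Cl)CC(=O)Cl | starting material
13 | 4-methyl-3,5-dioxoheptanoyl chloride (not isolated) | CCC(=O)C(C)C(=O)CC(=O)Cl | intermediate
14 | 6-ethyl-4-hydroxy-5-methyl-2H-pyran-2-one | CCc1oc(=O)cc(O)c1C | intermediate
15 | 3-[(dimethylamino)methyl]-6-ethyl-4-hydroxy-5-methyl-2H-pyran-2-one (not isolated) | CCc1oc(=O)c(CN(C)C)c(O)c1C | intermediate
16 | 6-ethyl-5-methyl-3-methylidene-2H-pyran-2,4(3H)-dione (not isolated) | CCC1=C(C)C(=O)C(=C)C(=O)O1 | intermediate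
17 | 3-{[(2R)-4,6-dihydroxy-5-(2-methylpropanoyl)-2-(prop-1-en-2-yl)-2,3-dihydro-1-benzofuran-7-yl]methyl}-6-ethyl-4-hydroxy-5-methyl-2H-pyran-2-one | C=C(C)[C@H]1Cc2c(O)c(C(=O)C(C)C)c(O)c(Cc3c(O)c(C)c(CC)oc3=O)c2O1 | target

Total step count: 8. Longest linear sequence: 7 steps (steps 1 to 6, then step 8); step 7 is a one-step side branch.

Steps most likely to fail

Step 5. The carbene carbon carries two ortho substituents and must enter the chiral porphyrin pocket, so carbene radical formation may be slow and facial discrimination poor; capture of the diazo group by the methallyl alkene is a second concern. The fallback keeps the same C3–C2 ring closure but gives up catalyst control of configuration. It sets out from 7: the unhindered achiral Co(TPP) (tetraphenylporphyrin complex of divalent cobalt), Cs2CO3, dioxane, 60 °C should close the ring through 8 to the racemic bis-pivalate F1. Methanolysis with NaOMe in MeOH should give the racemic diol F2. Preparative chromatography of F2 on a chiral stationary phase (amylose tris(3,5-dimethylphenylcarbamate)) should deliver the 2R enantiomer, with the 2S enantiomer F3 set aside. The route is rejoined at 10.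

Step 8. The methylene unit may be scrambled: methylene-dione 16 can be trapped by a second molecule of 14 to give the symmetrical bis-pyranone, and retro-Mannich or retro-Michael exchange can lead to symmetrical dimers. The fallback reverses the roles of the two partners. It sets out from 10: Eschenmoser's salt in CH2Cl2 at rt should aminomethylate C7 to give the Mannich base F4, which is isolated. Heating F4 with 14 in dioxane at 80 °C should expel dimethylamine to the ortho-quinone methide F5, which the nucleophilic C3 of 14 traps. The route is rejoined at 17.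

Step 3. Acylation of the hydroxyl wedged between the formyl and isobutyryl groups by the bulky acyl chloride may stay incomplete, cleavage in step 6 may be correspondingly slow, and O-to-N pivaloyl migration to the hydrazone anion could intervene in step 5. The fallback changes the protecting group to a small, base-stable acetal. It sets out from 5: NaH, MOMCl, DMF, 0 °C to rt should give the bis-MOM aldehyde F6. TsNHNH2 in MeOH should give its tosylhydrazone F7. The cobalt-catalysed closure under the conditions of step 5 should proceed through the diazo compound F8 to the (2R)-bis-MOM dihydrobenzofuran F9, with the weak allylic C–H preferred over the stronger OCH2O hydrogens of the neighbouring MOM group. Acetal exchange with HCl in MeOH at rt should remove both MOM groups. The route is rejoined at 10.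

Further compounds
F1 | step 5 | racemic 5-(2-methylpropanoyl)-2-(prop-1-en-2-yl)-2,3-dihydro-1-benzofuran-4,6-diyl bis(2,2-dimethylpropanoate) | C=C(C)C1Cc2c(OC(=O)C(C)(C)C)c(C(=O)C(C)C)c(OC(=O)C(C)(C)C)cc2O1
F2 | step 5 | racemic 1-[4,6-dihydroxy-2-(prop-1-en-2-yl)-2,3-dihydro-1-benzofuran-5-yl]-2-methylpropan-1-one | C=C(C)C1Cc2c(O)c(C(=O)C(C)C)c(O)cc2O1
F3 | step 5 | 1-[(2S)-4,6-dihydroxy-2-(prop-1-en-2-yl)-2,3-dihydro-1-benzofuran-5-yl]-2-methylpropan-1-one | C=C(C)[C@@H]1Cc2c(O)c(C(=O)C(C)C)c(O)cc2O1
F4 | step 8 | 1-[(2R)-7-[(dimethylamino)methyl]-4,6-dihydroxy-2-(prop-1-en-2-yl)-2,3-dihydro-1-benzofuran-5-yl]-2-methylpropan-1-one | C=C(C)[C@H]1Cc2c(O)c(C(=O)C(C)C)c(O)c(CN(C)C)c2O1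
F5 | step 8 | ortho-quinone methide, (2R)-4-hydroxy-7-methylidene-5-(2-methylpropanoyl)-2-(prop-1-en-2-yl)-2,3-dihydro-1-benzofuran-6(7H)-one | C=C(C)[C@H]1CC2=C(O1)C(=C)C(=O)C(C(=O)C(C)C)=C2O
F6 | step 3 | 2,4-bis(methoxymethoxy)-6-(2-methylprop-2-en-1-yloxy)-3-(2-methylpropanoyl)benzaldehyde | CC(C)C(=O)c1c(OCOC)cc(OCC(C)=C)c(C=O)c1OCOC
F7 | step 3 | (E)-N-tosylhydrazone of F6 | CC(C)C(=O)c1c(OCOC)cc(OCC(C)=C)c(/C=N/NS(=O)(=O)c2ccc(C)cc2)c1OCOC
F8 | step 3 | aryldiazomethane from F7 | CC(C)C(=O)c1c(OCOC)cc(OCC(C)=C)c(C=[N+]=[N-])c1OCOC
F9 | step 3 | 1-[(2R)-4,6-bis(methoxymethoxy)-2-(prop-1-en-2-yl)-2,3-dihydro-1-benzofuran-5-yl]-2-methylpropan-1-one | C=C(C)[C@H]1Cc2c(OCOC)c(C(=O)C(C)C)c(OCOC)cc2O1
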